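**Retrosynthetic overview**
1. Agrandol 7 is a (2S)-flavanone with a single stereocentre (C2). Disconnect C2–H back to the flavone 4 (8-prenyloroxylin A), which is reduced last by enantioselective hydride delivery to C2 of its 4-siloxyflavylium ion pair under a chiral hydrogen-bond-donor organocatalyst.
2. The C8–prenyl bond of 4 comes from a formal [1,3] O→C prenyl shift of the 7-O-prenyl ether 3; C6 is blocked by OMe, so C8 is the only acceptor. This two-step prenylation is preferred over one-step C-prenylation, which is low-yielding.
3. Ether 3 comes from chelation-controlled 7-O-alkylation of achiral oroxylin A 1 with prenyl bromide 2.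
4. Rings: the A, B and pyranone C rings arrive intact in 1. No ring is built; the C ring is only reduced in step 3.

Assumption: oroxylin A (achiral catalogue flavone) counts as a commercial starting material; "prenyl" = 3-methylbut-2-en-1-yl; catalyst C* = 3,5-bis(trifluoromethyl)anilino squaramide of tert-leucine 2-arylpyrrolidine amide (either antipode, from D- or L-tert-leucine).

**Step 1**
Reactants: 1 oroxylin A; 2 prenyl bromide
Product: 3 7-O-prenyloroxylin A [5-hydroxy-6-methoxy-7-(3-methylbut-2-enyloxy)flavone]
Conditions: 2 (1.1 equiv), K2CO3 (1.5 equiv), acetone, reflux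
Reagents that add atoms: prenyl bromide (2), CC(C)=CCBr
Why: Williamson etherification; the 5-OH is locked in a hydrogen bond to C4=O, so only the acidic 7-OH is alkylated.

**Step 2**
Reactants: 3 7-O-prenyloroxylin A
Product: 4 8-prenyloroxylin A [5,7-dihydroxy-6-methoxy-8-(3-methylbut-2-enyl)flavone]
Conditions: montmorillonite K10, CH2Cl2, 0 °C → rt
Reagents that add atoms: none
Why: Known clay-mediated formal [1,3] O→C prenyl shift (surface ion-pair Friedel–Crafts re-alkylation) of an aryl prenyl ether; with C6 blocked by OMe, C8 is the only free, doubly activated ring position, and no stereocentre is formed.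

**Step 3**
Reactants: 4 8-prenyloroxylin A
Product: 7 agrandol [(2S)-5,7-dihydroxy-6-methoxy-8-prenylflavanone], via tris-TMS flavylium triflate 5 (not isolated), via tris-TMS 2H-chromene silyl enol ether 6 (not isolated)
Conditions: TMSOTf (3.3 equiv), 2,6-lutidine (3.5 equiv), CH2Cl2, 0 → 40 °C; then C* (10 mol %), diethyl Hantzsch ester (1.3 equiv), PhMe/CH2Cl2, −60 °C; then citric acid, aq. MeOH, 0 °C
Reagents that add atoms: none
Why: Proposed new method: enantioselective ion-pair transfer hydrogenation of an in-situ 4-siloxyflavylium triflate; silylating both phenols and the pyrone carbonyl turns the unreactive vinylogous ester into flavylium 5, whose most electrophilic site is C2 (C4 is deactivated by its OSi donor and shielded by the peri 5-OTMS); the squaramide binds the triflate, draws the tight ion pair into solution as a more electrophilic chiral ion pair and, through the same bound anion, hydrogen-bonds the Hantzsch ester N–H so that hydride adds to the Re face of C2 (the catalyst antipode that gives this sense is chosen by screening), setting (2S) in silyl enol ether 6, which mild acid methanolysis converts to the ketone and free phenols without touching C2 or the lutidine-buffered prenyl group; closest known reaction type: hydrogen-bond-donor (squaramide, thiourea, silanediol) anion-binding catalysed enantioselective additions of silyl ketene acetals to 4-siloxybenzopyrylium triflates generated from chromones and silyl triflates, together with chiral-counterion Hantzsch ester reductions of benzopyrylium and quinolinium ions.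

**Compound list**
1 | oroxylin A (5,7-dihydroxy-6-methoxy-2-phenyl-4H-chromen-4-one) | COc1c(O)cc2oc(-c3ccccc3)cc(=O)c2c1O | starting material
2 | prenyl bromide (1-bromo-3-methylbut-2-ene) | CC(C)=CCBr | starting material
3 | 5-hydroxy-6-methoxy-7-(3-methylbut-2-enyloxy)-2-phenyl-4H-chromen-4-one | COc1c(OCC=C(C)C)cc2oc(-c3ccccc3)cc(=O)c2c1O | intermediate
4 | 5,7-dihydroxy-6-methoxy-8-(3-methylbut-2-enyl)-2-phenyl-4H-chromen-4-one | COc1c(O)c(CC=C(C)C)c2oc(-c3ccccc3)cc(=O)c2c1O | intermediate
5 | 6-methoxy-8-(3-methylbut-2-enyl)-2-phenyl-4,5,7-tris(trimethylsilyloxy)chromenylium triflate | COc1c(O[Si](C)(C)C)c(CC=C(C)C)c2[o+]c(-c3ccccc3)cc(O[Si](C)(C)C)c2c1O[Si](C)(C)C.[O-]S(=O)(=O)C(F)(F)F | intermediate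
6 | (2S)-6-methoxy-8-(3-methylbut-2-enyl)-2-phenyl-4,5,7-tris(trimethylsilyloxy)-2H-chromene | COc1c(O[Si](C)(C)C)c(CC=C(C)C)c2c(c1O[Si](C)(C)C)C(O[Si](C)(C)C)=C[C@@H](c1ccccc1)O2 | intermediate
7 | agrandol, (2S)-5,7-dihydroxy-6-methoxy-8-(3-methylbut-2-enyl)-2-phenyl-2,3-dihydro-4H-chromen-4-one | COc1c(O)c(CC=C(C)C)c2c(c1O)C(=O)C[C@@H](c1ccccc1)O2 | target

**Total step count:** 3. **Longest linear sequence:** 3 steps (1 → 3 → 4 → 7).

**Steps most likely to fail, with fallbacks**

Step 3 (proposed new reaction). The risks are a racemic background reduction of the free ion pair, hydride addition at C4 instead of C2, and low ee. The fallback sets out from 4 and uses known chemistry. Both phenols are silylated (TBSOTf, 2,6-lutidine, CH2Cl2) to give 5,7-bis(tert-butyldimethylsilyloxy)-6-methoxy-8-prenylflavone F1. Copper hydride-catalysed asymmetric conjugate reduction then follows (Cu(OAc)2, DTBM-SEGPHOS antipode giving 2S, (EtO)2MeSiH, t-BuOH, toluene). This reaction class is established for 2-substituted chromones and leaves the trisubstituted prenyl alkene alone. It gives (2S)-5,7-bis(tert-butyldimethylsilyloxy)-6-methoxy-8-prenylflavanone F2. Desilylation with Et3N·3HF in THF is non-basic, so there is no retro-oxa-Michael racemisation, and it comes back to the route at 7.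

Step 2 (clay [1,3] shift). The risks are loss of the prenyl group back to 1 and acid cyclisation of 4 to the dimethylchroman. The fallback sets out from 1. Allyl bromide and K2CO3 in acetone give 7-O-allyloroxylin A F3. Thermal aromatic Claisen rearrangement (N,N-diethylaniline, 200 °C) can deliver allyl only to C8, giving 8-allyloroxylin A F4. Olefin cross-metathesis with 2-methyl-2-butene (Grubbs II, CH2Cl2, 40 °C) converts allyl to prenyl and comes back to the route at 4.

Step 1 (O-prenylation). The risks are competing C-alkylation or over-alkylation. The fallback sets out from 1 and alkylates carbon directly: Friedel–Crafts C-prenylation at C8, the only free ring position, with 2-methylbut-3-en-2-ol and BF3·OEt2 in dioxane at rt. It is lower yielding but skips 3, makes no new compound (F0), and comes back to the route at 4.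

**Further compounds**
F1 | step 3 | 5,7-bis(tert-butyldimethylsilyloxy)-6-methoxy-8-(3-methylbut-2-enyl)-2-phenyl-4H-chromen-4-one | COc1c(O[Si](C)(C)C(C)(C)C)c(CC=C(C)C)c2oc(-c3ccccc3)cc(=O)c2c1O[Si](C)(C)C(C)(C)C
F2 | step 3 | (2S)-5,7-bis(tert-butyldimethylsilyloxy)-6-methoxy-8-(3-methylbut-2-enyl)-2-phenylchroman-4-one | COc1c(O[Si](C)(C)C(C)(C)C)c(CC=C(C)C)c2c(c1O[Si](C)(C)C(C)(C)C)C(=O)C[C@@H](c1ccccc1)O2
F3 | step 2 | 7-(allyloxy)-5-hydroxy-6-methoxy-2-phenyl-4H-chromen-4-one | COc1c(OCC=C)cc2oc(-c3ccccc3)cc(=O)c2c1O
F4 | step 2 | 8-allyl-5,7-dihydroxy-6-methoxy-2-phenyl-4H-chromen-4-one | COc1c(O)c(CC=C)c2oc(-c3ccccc3)cc(=O)c2c1O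
F0 | step 1 | none | none
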